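**Plan**
- Retrosynthesis: the acyl C–O bond of the side-chain ester is cut first (shikonin plus an O-silylated 3-hydroxy-3-methylbutanoic acid). Then three bonds of the quinone ring are cut, C3–C4, C1–C2 and C1–C8a, giving an aryl(methoxy)carbene complex of chromium, a terminal propargylic silyl ether and one CO ligand.
- Enabling feature: the ring C1–C2–C3–C4–C4a–C8a has oxygen at C1 and C4, the side chain at C2, hydrogen at C3, and is fused at C4a/C8a to a para-dioxygenated benzo ring (C5–C8). CO supplies C1, a terminal alkyne C2/C3, the carbene carbon C4, and a 2,5-dioxygenated aryl the rest.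
- Forward: the benzenoid ring comes from hydroquinone; the second ring is closed in one benzannulation as a 4-methoxy-1-naphthol, oxidised to the quinone and unmasked to the naphthazarin; the acyl chain is attached last.
- Stereochemistry: the only stereocentre (C1', R, as in shikonin) is set by Noyori transfer hydrogenation of a silyl ynone before the annulation; no later step breaks a bond at that carbon.

Key step: step 8

Remark: 2-substituted naphthazarins are rapidly equilibrating tautomers, so shikonin and its esters are written throughout in the tautomer of the target SMILES.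

**Route**

Step 1
Reactants: 1 hydroquinone
Product: 2 1,4-bis(methoxymethoxy)benzene
Conditions: NaH, DMF, 0 °C; MOMCl, 0 °C → rt
Reagents that add atoms: chloromethyl methyl ether (MOMCl), COCCl
Why: Williamson-type O-alkylation of the bis-phenoxide with the reactive α-chloro ether is a standard MOM protection and installs acetals that direct lithiation and later come off without an oxidant.

Step 2
Reactants: 2 1,4-bis(methoxymethoxy)benzene; 3 chromium hexacarbonyl
Product: 6 pentacarbonyl{[2,5-bis(methoxymethoxy)phenyl](methoxy)methylene}chromium(0), via 2-lithio-1,4-bis(methoxymethoxy)benzene 4 (not isolated), via lithium acylpentacarbonylchromate 5 (not isolated)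
Conditions: n-BuLi, THF, 0 °C; Cr(CO)6, THF, 0 °C → rt; evaporate; Me3OBF4, CH2Cl2, 0 °C → rt
Reagents that add atoms: trimethyloxonium tetrafluoroborate, C[O+](C)C.F[B-](F)(F)F
Why: Fischer carbene synthesis, in which MOM-directed ortho-lithiation gives an aryllithium that adds to a CO ligand and the resulting acylate is O-methylated by the hard oxonium salt, as is established for 2,5-dialkoxyphenyl complexes.

Step 3
Reactants: 7 4-methylpent-3-enoic acid
Product: 9 N-methoxy-N,4-dimethylpent-3-enamide, via 1-(4-methylpent-3-enoyl)imidazole 8 (not isolated)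
Conditions: CDI, CH2Cl2, 0 °C → rt; MeNH(OMe)·HCl, rt
Reagents that add atoms: N,O-dimethylhydroxylamine hydrochloride, CNOC.Cl
Why: Weinreb amide formation through the acylimidazole runs under near-neutral conditions that should leave the skipped trisubstituted alkene in place.

Step 4
Reactants: 9 N-methoxy-N,4-dimethylpent-3-enamide; 10 trimethylsilylacetylene
Product: 12 6-methyl-1-(trimethylsilyl)hept-5-en-1-yn-3-one, via lithium (trimethylsilyl)acetylide 11 (not isolated)
Conditions: 10, n-BuLi, THF, −78 °C; then 9, −78 → −20 °C; aq. NH4Cl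
Reagents that add atoms: none
Why: Weinreb ketone synthesis, in which the N-methoxy-N-methylamide takes up a single equivalent of the weakly basic acetylide and releases the ynone only on aqueous quench, so over-addition and enolisation should stay minor.

Step 5
Reactants: 12 6-methyl-1-(trimethylsilyl)hept-5-en-1-yn-3-one
Product: 13 (R)-6-methyl-1-(trimethylsilyl)hept-5-en-1-yn-3-ol
Conditions: Ru[(R,R)-TsDPEN](p-cymene) (preformed amido complex, 1 mol %), i-PrOH, rt
Reagents that add atoms: none
Why: Noyori asymmetric transfer hydrogenation of an alkynyl ketone, in which the Ru–H/N–H catalyst distinguishes the alkynyl from the alkyl flank, and the (R,R)-ligand is expected to give the R carbinol by the established (S,S)→(S) correlation for alkyl alkynyl ketones under base-free conditions.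

Step 6
Reactants: 13 (R)-6-methyl-1-(trimethylsilyl)hept-5-en-1-yn-3-ol
Product: 14 (R)-tert-butyldimethyl{[6-methyl-1-(trimethylsilyl)hept-5-en-1-yn-3-yl]oxy}silane
Conditions: TBSCl, imidazole, DMF, rt
Reagents that add atoms: tert-butyldimethylsilyl chloride, CC(C)(C)[Si](C)(C)Cl
Why: Standard imidazole-promoted O-silylation of a secondary alcohol breaks no bond at the stereocentre and gives a non-volatile, non-ionisable propargylic ether.

Step 7
Reactants: 14 (R)-tert-butyldimethyl{[6-methyl-1-(trimethylsilyl)hept-5-en-1-yn-3-yl]oxy}silane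
Product: 15 (R)-tert-butyldimethyl[(6-methylhept-5-en-1-yn-3-yl)oxy]silane
Conditions: K2CO3 (cat.), MeOH, rt
Reagents that add atoms: none
Why: Base-catalysed methanolytic cleavage of the alkynyl C–Si bond is selective over the O-TBS ether and frees the terminal alkyne.

Step 8
Reactants: 6 pentacarbonyl{[2,5-bis(methoxymethoxy)phenyl](methoxy)methylene}chromium(0); 15 (R)-tert-butyldimethyl[(6-methylhept-5-en-1-yn-3-yl)oxy]silane
Product: 17 (R)-2-[1-(tert-butyldimethylsilyloxy)-4-methylpent-3-enyl]-4-methoxy-5,8-bis(methoxymethoxy)naphthalen-1-ol, via tricarbonylchromium naphthol complex 16 (not isolated)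
Conditions: 15 (1.5 equiv), degassed THF, 50 °C, Ar; then air, Et2O, rt; 17 handled under Ar and used at once
Reagents that add atoms: none
Why: Thermal loss of one CO from 6, assisted by the ortho acetal oxygen, opens a site for alkyne 15, which inserts into the Cr=C bond with its unsubstituted terminus bonded to the carbene carbon (C3–C4), and CO insertion then gives an η4-vinylketene complex (C1–C2). The six-membered ring is closed by 6π-electrocyclisation of this aryl-vinylketene onto the only free ortho carbon of the arene (C1–C8a), and tautomerisation gives the naphthol as its Cr(CO)3 complex 16, which air demetalates to 17. This is the Dötz benzannulation, the closest precedent being 2,5-dialkoxyphenyl(methoxy)carbene complexes reacting with terminal alkynes and propargylic silyl ethers. No stereocentre is formed; the propargylic centre should survive because nothing ionises or deprotonates it (a silyl ether is a poor leaving group), and the face isomerism of 16 disappears on decomplexation. Phenol formation must beat cyclobutenone and indene formation, which the aryl carbene, the coordinating solvent and excess alkyne favour. The regiochemistry is set by the size difference between H and the branched silyloxyalkyl group, which places the large group next to the CO-derived carbon, and a slip would be harmless because both orientations give the same quinone 18 on the symmetric 5,8-bis-MOM core.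

Step 9
Reactants: 17 (R)-2-[1-(tert-butyldimethylsilyloxy)-4-methylpent-3-enyl]-4-methoxy-5,8-bis(methoxymethoxy)naphthalen-1-ol
Product: 18 (R)-2-[1-(tert-butyldimethylsilyloxy)-4-methylpent-3-enyl]-5,8-bis(methoxymethoxy)naphthalene-1,4-dione
Conditions: PhI(OAc)2, MeCN/H2O, 0 °C
Reagents that add atoms: water, O
Why: Hypervalent-iodine oxidation of a para-methoxyphenol to the para-quinone (ipso attack of water, loss of methanol) acts only on the ring bearing the free phenol and should spare the silyl ether, the acetals and the alkene.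

Step 10
Reactants: 18 (R)-2-[1-(tert-butyldimethylsilyloxy)-4-methylpent-3-enyl]-5,8-bis(methoxymethoxy)naphthalene-1,4-dione
Product: 19 shikonin, (R)-5,8-dihydroxy-2-(1-hydroxy-4-methylpent-3-enyl)naphthalene-1,4-dione
Conditions: 2 M aq. HCl, THF/i-PrOH, rt, dark
Reagents that add atoms: none
Why: Acid hydrolysis of the two aryl MOM acetals, assisted by the peri carbonyl groups, and of the secondary silyl ether should give the hydrogen-bonded naphthazarin without breaking the C–O bond at the stereocentre.

Step 11
Reactants: 20 3-hydroxy-3-methylbutanoic acid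
Product: 22 3-methyl-3-(triethylsilyloxy)butanoic acid, via triethylsilyl 3-methyl-3-(triethylsilyloxy)butanoate 21 (not isolated)
Conditions: TESOTf, 2,6-lutidine, CH2Cl2, 0 °C; then MeOH/H2O, rt
Reagents that add atoms: triethylsilyl trifluoromethanesulfonate, CC[Si](CC)(CC)OS(=O)(=O)C(F)(F)F
Why: Silyl triflate/lutidine silylation caps both the tertiary alcohol and the acid, and the much more labile silyl ester is then solvolysed selectively to leave the tertiary TES ether.

Step 12
Reactants: 19 shikonin; 22 3-methyl-3-(triethylsilyloxy)butanoic acid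
Product: 23 (R)-1-(5,8-dihydroxy-1,4-dioxo-1,4-dihydronaphthalen-2-yl)-4-methylpent-3-enyl 3-methyl-3-(triethylsilyloxy)butanoate
Conditions: DCC, DMAP (cat.), CH2Cl2, 0 °C → rt, dark
Reagents that add atoms: none
Why: Steglich esterification acylates only the side-chain secondary alcohol because both peri phenols are tied up in hydrogen bonds to the quinone carbonyls, and acyl transfer to oxygen retains the R configuration.

Step 13
Reactants: 23 (R)-1-(5,8-dihydroxy-1,4-dioxo-1,4-dihydronaphthalen-2-yl)-4-methylpent-3-enyl 3-methyl-3-(triethylsilyloxy)butanoate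
Product: 24 beta-HIVS, (R)-1-(5,8-dihydroxy-1,4-dioxo-1,4-dihydronaphthalen-2-yl)-4-methylpent-3-enyl 3-hydroxy-3-methylbutanoate
Conditions: HF·pyridine, THF/pyridine, 0 °C → rt
Reagents that add atoms: none
Why: Fluoride-mediated cleavage of the tertiary triethylsilyl ether under buffered, weakly acidic conditions removes the last protecting group without hydrolysing or dehydrating the β-hydroxy ester.

**Compound list**

1 | hydroquinone | Oc1ccc(O)cc1 | starting material
2 | 1,4-bis(methoxymethoxy)benzene | COCOc1ccc(OCOC)cc1 | intermediate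
3 | chromium hexacarbonyl | O=C=[Cr](=C=O)(=C=O)(=C=O)(=C=O)=C=O | starting material
4 | 2-lithio-1,4-bis(methoxymethoxy)benzene | COCOc1ccc(OCOC)c([Li])c1 | intermediate
5 | lithium pentacarbonyl{[2,5-bis(methoxymethoxy)phenyl](oxido)methylene}chromate | [Li+].COCOc1ccc(OCOC)c(c1)C([O-])=[Cr](=C=O)(=C=O)(=C=O)(=C=O)=C=O | intermediate
6 | pentacarbonyl{[2,5-bis(methoxymethoxy)phenyl](methoxy)methylene}chromium(0) | COCOc1ccc(OCOC)c(c1)C(OC)=[Cr](=C=O)(=C=O)(=C=O)(=C=O)=C=O | intermediate
7 | 4-methylpent-3-enoic acid | CC(C)=CCC(=O)O | starting material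
8 | 1-(4-methylpent-3-enoyl)imidazole | CC(C)=CCC(=O)n1ccnc1 | intermediate
9 | N-methoxy-N,4-dimethylpent-3-enamide | CC(C)=CCC(=O)N(C)OC | intermediate
10 | trimethylsilylacetylene | C#C[Si](C)(C)C | starting material
11 | lithium (trimethylsilyl)acetylide | [Li]C#C[Si](C)(C)C | intermediate
12 | 6-methyl-1-(trimethylsilyl)hept-5-en-1-yn-3-one | CC(C)=CCC(=O)C#C[Si](C)(C)C | intermediate
13 | (R)-6-methyl-1-(trimethylsilyl)hept-5-en-1-yn-3-ol | CC(C)=CC[C@@H](O)C#C[Si](C)(C)C | intermediate
14 | (R)-tert-butyldimethyl{[6-methyl-1-(trimethylsilyl)hept-5-en-1-yn-3-yl]oxy}silane | CC(C)=CC[C@@H](O[Si](C)(C)C(C)(C)C)C#C[Si](C)(C)C | intermediate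
15 | (R)-tert-butyldimethyl[(6-methylhept-5-en-1-yn-3-yl)oxy]silane | CC(C)=CC[C@@H](O[Si](C)(C)C(C)(C)C)C#C | intermediate
16 | tricarbonyl(η6-naphthol)chromium complex of 17 (Cr on the newly formed ring, face isomers; written as ligand plus Cr(CO)3 fragment) | CC(C)=CC[C@@H](O[Si](C)(C)C(C)(C)C)c1cc(OC)c2c(OCOC)ccc(OCOC)c2c1O.O=C=[Cr](=C=O)=C=O | intermediate
17 | (R)-2-[1-(tert-butyldimethylsilyloxy)-4-methylpent-3-enyl]-4-methoxy-5,8-bis(methoxymethoxy)naphthalen-1-ol | CC(C)=CC[C@@H](O[Si](C)(C)C(C)(C)C)c1cc(OC)c2c(OCOC)ccc(OCOC)c2c1O | intermediate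
18 | (R)-2-[1-(tert-butyldimethylsilyloxy)-4-methylpent-3-enyl]-5,8-bis(methoxymethoxy)naphthalene-1,4-dione | CC(C)=CC[C@@H](O[Si](C)(C)C(C)(C)C)C1=CC(=O)c2c(OCOC)ccc(OCOC)c2C1=O | intermediate
19 | shikonin, (R)-5,8-dihydroxy-2-(1-hydroxy-4-methylpent-3-enyl)naphthalene-1,4-dione | CC(C)=CC[C@@H](O)C1=CC(=O)c2c(O)ccc(O)c2C1=O | intermediate
20 | 3-hydroxy-3-methylbutanoic acid | CC(C)(O)CC(=O)O | starting material
21 | triethylsilyl 3-methyl-3-(triethylsilyloxy)butanoate | CC[Si](CC)(CC)OC(C)(C)CC(=O)O[Si](CC)(CC)CC | intermediate
22 | 3-methyl-3-(triethylsilyloxy)butanoic acid | CC[Si](CC)(CC)OC(C)(C)CC(=O)O | intermediate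
23 | (R)-1-(5,8-dihydroxy-1,4-dioxo-1,4-dihydronaphthalen-2-yl)-4-methylpent-3-enyl 3-methyl-3-(triethylsilyloxy)butanoate | CC(C)=CC[C@@H](OC(=O)CC(C)(C)O[Si](CC)(CC)CC)C1=CC(=O)c2c(O)ccc(O)c2C1=O | intermediate
24 | beta-HIVS, (R)-1-(5,8-dihydroxy-1,4-dioxo-1,4-dihydronaphthalen-2-yl)-4-methylpent-3-enyl 3-hydroxy-3-methylbutanoate | CC(C)=CC[C@@H](OC(=O)CC(C)(C)O)C1=CC(=O)c2c(O)ccc(O)c2C1=O | target

**Step count**

Total: 13 steps. Longest linear sequence: 10 steps (steps 3–10, 12, 13, from acid 7).

**Steps most likely to fail**

1. Step 8. After alkyne insertion the metal intermediates may divert to cyclobutenone, indene or furan products, or the ortho-chelated carbene may decompose before annulation, so that little naphthol forms. The fallback gives up the ring-forming step, makes the C2–C1' bond on a preformed naphthalene, and sets out from Weinreb amide 9. Commercial naphthazarin is reduced with Na2S2O4 and exhaustively alkylated (NaH, MOMCl) to 1,4,5,8-tetrakis(methoxymethoxy)naphthalene F1. MOM-directed lithiation (n-BuLi, THF, 0 °C) and acylation with 9 should give 4-methyl-1-[1,4,5,8-tetrakis(methoxymethoxy)naphthalen-2-yl]pent-3-en-1-one F2. Reduction with (+)-DIP-Cl is expected, by the usual aryl alkyl ketone model, to give (R)-4-methyl-1-[1,4,5,8-tetrakis(methoxymethoxy)naphthalen-2-yl]pent-3-en-1-ol F3. Silylation (TBSCl, imidazole) gives its tert-butyldimethylsilyl ether F4. Oxidation with CAN in aqueous MeCN removes one para pair of MOM groups and should give quinone 18 together with its ring isomer (R)-6-[1-(tert-butyldimethylsilyloxy)-4-methylpent-3-enyl]-5,8-bis(methoxymethoxy)naphthalene-1,4-dione F5. The pair need not be separated, since the conditions of step 10 turn both into the same naphthazarin; the fallback thus comes back to the route at 18 and, for the isomer, at 19.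

2. Step 10. Cleavage of the second MOM acetal may be slow enough that the freed carbinol sits in acid for long, and then cyclisation onto the trisubstituted alkene or benzylic solvolysis with loss of configuration can compete. The fallback changes the order of events so that the carbinol is never free under acid, and sets out from 18. HF·pyridine removes only the silyl ether to give (R)-2-(1-hydroxy-4-methylpent-3-enyl)-5,8-bis(methoxymethoxy)naphthalene-1,4-dione F6. Steglich esterification with acid 22 gives (R)-1-[5,8-bis(methoxymethoxy)-1,4-dioxo-1,4-dihydronaphthalen-2-yl]-4-methylpent-3-enyl 3-methyl-3-(triethylsilyloxy)butanoate F7. Dilute HCl in THF/i-PrOH at 0 °C then removes both MOM acetals and the TES ether from the already acylated compound, which comes back to the route at the target 24.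

3. Step 5. The skipped double bond may migrate into conjugation with the ynone under the hydrogen-transfer conditions, or the catalyst may discriminate poorly between the alkynyl and the allylic methylene flank, giving low enantiopurity. The fallback replaces asymmetric catalysis by resolution and sets out from ynone 12. Luche reduction (NaBH4, CeCl3, MeOH, −78 °C) gives racemic 6-methyl-1-(trimethylsilyl)hept-5-en-1-yn-3-ol F8, and K2CO3/MeOH gives racemic 6-methylhept-5-en-1-yn-3-ol F9. Lipase-catalysed acetylation (Candida antarctica lipase B, vinyl acetate, hexane) should, by the Kazlauskas rule with the slim ethynyl group as the medium substituent, convert the S enantiomer into (S)-6-methylhept-5-en-1-yn-3-yl acetate F10 and leave (R)-6-methylhept-5-en-1-yn-3-ol F11. After separation and a check of the configuration by Mosher ester analysis, silylation of F11 (TBSCl, imidazole) comes back to the route at 15.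

**Further compounds**

F1 | step 8 | 1,4,5,8-tetrakis(methoxymethoxy)naphthalene | COCOc1ccc(OCOC)c2c(OCOC)ccc(OCOC)c12
F2 | step 8 | 4-methyl-1-[1,4,5,8-tetrakis(methoxymethoxy)naphthalen-2-yl]pent-3-en-1-one | CC(C)=CCC(=O)c1cc(OCOC)c2c(OCOC)ccc(OCOC)c2c1OCOC
F3 | step 8 | (R)-4-methyl-1-[1,4,5,8-tetrakis(methoxymethoxy)naphthalen-2-yl]pent-3-en-1-ol | CC(C)=CC[C@@H](O)c1cc(OCOC)c2c(OCOC)ccc(OCOC)c2c1OCOC
F4 | step 8 | (R)-tert-butyldimethyl{4-methyl-1-[1,4,5,8-tetrakis(methoxymethoxy)naphthalen-2-yl]pent-3-enyloxy}silane | CC(C)=CC[C@@H](O[Si](C)(C)C(C)(C)C)c1cc(OCOC)c2c(OCOC)ccc(OCOC)c2c1OCOC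
F5 | step 8 | (R)-6-[1-(tert-butyldimethylsilyloxy)-4-methylpent-3-enyl]-5,8-bis(methoxymethoxy)naphthalene-1,4-dione | CC(C)=CC[C@@H](O[Si](C)(C)C(C)(C)C)c1cc(OCOC)c2C(=O)C=CC(=O)c2c1OCOC
F6 | step 10 | (R)-2-(1-hydroxy-4-methylpent-3-enyl)-5,8-bis(methoxymethoxy)naphthalene-1,4-dione | CC(C)=CC[C@@H](O)C1=CC(=O)c2c(OCOC)ccc(OCOC)c2C1=O
F7 | step 10 | (R)-1-[5,8-bis(methoxymethoxy)-1,4-dioxo-1,4-dihydronaphthalen-2-yl]-4-methylpent-3-enyl 3-methyl-3-(triethylsilyloxy)butanoate | CC(C)=CC[C@@H](OC(=O)CC(C)(C)O[Si](CC)(CC)CC)C1=CC(=O)c2c(OCOC)ccc(OCOC)c2C1=O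
F8 | step 5 | rac-6-methyl-1-(trimethylsilyl)hept-5-en-1-yn-3-ol | CC(C)=CCC(O)C#C[Si](C)(C)C
F9 | step 5 | rac-6-methylhept-5-en-1-yn-3-ol | CC(C)=CCC(O)C#C
F10 | step 5 | (S)-6-methylhept-5-en-1-yn-3-yl acetate | CC(C)=CC[C@H](OC(C)=O)C#C
F11 | step 5 | (R)-6-methylhept-5-en-1-yn-3-ol | CC(C)=CC[C@@H](O)C#C
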